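## The problem

The target joins two diterpenoid halves through a six-membered carbocycle: a trans-decalin with a C20 carboxyl on C10, a C8 methylidene and a CH2 link (C11) on C9, and a 7′β-acetoxy totarane whose phenol oxygen (O13′) and aryl carbon C14′ are tied into a benzofuran-2(3H)-one. The lactone α-carbon (C4″) is the spiro centre of the new ring. It is quaternary and sits on an aryl carbon flanked by the phenol oxygen on one side and by ring B with its C7′ acetoxy group on the other, so it is the most crowded atom of the molecule. There are nine stereocentres. C5/C10 of the decalin can be bought, C9 is epimerisable next to a C8 carbonyl, C5′/C10′ come from a polyene cyclisation, and C7′ can follow the C10′ methyl. C4″ is remote from all of these and needs external control. Once C4″ is set it can direct C3″ and C1″, because the aryl and carbonyl faces of the new ring differ strongly. The fragile groups are the two 1,1-disubstituted alkenes (strong protic acid), the allylic alcohol beside a methylidene, the aryl lactone (nucleophiles) and the C20 acid, which is too hindered for acyl substitution. A free C7′ hydroxyl beside the carboxyl or the aryl lactone could close a six-membered lactone of its own. The enabling feature is that C4″ carries an aryl ring and a carboxyl carbon while C1″ is an oxidised carbon and C3″ carries the link. Ring C1″–C6″ is therefore the retron of a 4,4-disubstituted cyclohex-2-enone, that is, of a Robinson annulation of an α-aryl β-keto ester.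

## Retrosynthesis

**Late functional groups.** Target 39 is the free acid of silyl ester 38. The C1″ carbinol of 38 comes from the ketone of methylidene enone 37. The methylidene carbon of 37 is attached through the regiodefined silyl enol ether 34, and 34 comes from conjugate reduction of cyclohexenone 33. These cuts remove two stereocentres and both acid-sensitive groups of the new ring. In the forward sense both hydride additions must come from the lactone-carbonyl face of the ring.

**Lactone C–O bond.** Spirolactone 33 is opened to acetate 32, which holds a MOM-protected phenol and a tert-butyl ester. The acetate of 32 is put on in place of the silyl ether of 30 before the lactone exists, so O7′ is never free beside the carboxyl. The forward step must unmask phenol and acid without a strong protic acid.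

**Key cut: C4″–C5″ and C2″=C3″.** Enone 30 is cut into keto ester 26 and methyl vinyl ketone 27. The neighbouring options would form the aryl–quaternary carbon bond (C14′–C4″) directly, by arylation or rearrangement at the crowded position. This cut instead makes C4″ from a planar, stabilised enolate and an unhindered acceptor, and closes the ring at the same stage. One ring and the quaternary stereocentre disappear. The forward reaction must control one new stereocentre and the direction of the aldol closure.

**Ketone–α-carbon bond.** Keto ester 26 is cut between C3″ and C4″ into decalin acetic acid 11 and tert-butyl arylacetate 24, joined forward by a crossed Claisen acylation through imidazolide 25. The two fragments are of similar size, so the route is convergent up to the step before the key step.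

**Aryl half.** Arylacetate 24 comes from aryl bromide 23 by palladium-catalysed coupling with an acetate enolate; this makes the C14′–C15′ bond on a CH2 carbon, where crowding matters least. The C7′ oxygen of 23 goes back through alcohol 22 and ketone 21 to benzylic oxidation of tricycle 18; the MOM group replaces the methyl ether at phenol 20.

**Totarane skeleton.** Tricycle 18 is cut at C4′–C5′ and C9′–C10′ to aryl diene 17, the substrate of an enantioselective cation–olefin bicyclisation. The bromine of 17 blocks the second ortho position and later serves as the coupling handle. 17 comes from benzyl chloride 14 (from aldehyde 12) and geranyl chloride 15.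

**Decalin side chain.** Acid 11 comes from methylidene ester 10 and ketone 9. The C9–C11 bond of 9 is made by alkylating β-keto ester 7 at C9, giving 8; the old ring-C carboxyl on C9 only directs the alkylation and then leaves as CO2. A plain C8 ketone would alkylate at C7, which is why this order is chosen.

**Ring C excision.** β-Keto ester 7 comes from carnosic acid 1 via silyl ester 2. The C11–C12 bond is cut by oxygen insertion (anhydride 3, diester 5), the diene is moved to C8=C14 by 1,6-reduction (6), and that alkene is cut by ozone. Carnosic acid supplies C5, C10 and the C20 carboxyl at the right oxidation level.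

## Roads not taken

**Alternative 1:** The cut is the C11–C12 bond of ring C of carnosic acid. Forward, a peracid inserts oxygen between the two carbonyls of the carnosate-derived ortho-quinone A2 and gives the decalin-fused muconic anhydride A1. Merits: three atoms of the decalin (C5, C10, C20) arrive with correct configuration and oxidation level, and the reaction type is known on hindered quinones. Weak points for this target: as the defining step of a plan it forms no bond of the target. It leaves a carboxyl directly on C9, one carbon short of the CH2–C(=O) link, and it has no answer to the quaternary C4″ or to the union of the halves. Comparison: as a source of the decalin this road is as good as any, and the chosen route runs the same oxygen insertion on 2 (giving 3) as a supporting operation. What the chosen plan adds is a solution to the hard part.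

**Alternative 2:** The cut is C4–C5 and C9–C10 of the decalin, made late on a substrate that already carries the spirolactone enone. Forward, MeAlCl2 opens a terminal epoxide, the cation passes through two trisubstituted alkenes, and an allylsilane terminator loses silicon to give the C8 methylidene of A3. Merits: C5, C9 and C10 are set in one step from one epoxide, the methylidene arises directly, and neither a degradation nor the crowded C9 alkylation (step 5 here) is needed. Weak points: A3 has a 3β-hydroxyl that the target lacks and C20 at the alcohol level, so deoxygenation and two oxidations follow late. The central alkene is deactivated by its allylic silyloxymethyl group, and the Lewis acid meets an enone, an aryl lactone and a benzylic silyl ether. The quaternary C4″ must already exist, so the central problem is moved, not solved. Comparison: this road is probably shorter for the decalin itself. The chosen plan offers correct oxidation states from 1, no late cationic step and a convergent union of 11 and 24.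

**Alternative 3:** The cut is the C14′–C4″ bond together with the lactone C–O bond. Forward, a cyclohex-2-enyl group migrates thermally from the phenol oxygen to the ortho carbon C14′ ([3,3] shift onto the ester-bearing alkene carbon), and the liberated phenol lactonises to give A4. Merits: the configuration of C4″ comes by suprafacial chirality transfer from a secondary allylic carbinol, which is easy to set and independent of any catalyst–substrate pairing; the lactone closes in the same operation. Weak points: the migration terminus is a fully substituted, electron-poor alkene carbon and the receiving carbon is the peri-hindered C14′. The other ortho position must be blocked by bromine (present in A4) and cleared later, and prolonged heating endangers the benzylic acetate. Comparison: in stereochemical logic this road is better than the chosen one, which relies on catalyst control over a large chiral substrate. In return the chosen plan makes the quaternary centre by a far less demanding bond formation and makes the aryl–carbon bond early on a CH2 carbon; the C4″ epimers of 30 are diastereomers and can be separated.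

Key step: step 20

Remark: centres that a later step erases (C9 and C13 of 6, C9 of 7 and 8, the α-carbon of 26, the carbinol of 29, C2″ of 35 and 36) are carried as mixtures and left undefined. Atom labels are labdane numbers for the decalin, primed totarane numbers for the aryl half, and double-primed numbers for the new ring (C1″ carbonyl or carbinol, C3″ link-bearing, C4″ spiro).

## Route

Step 1
Reactants: 1 carnosic acid
Product: 2 2-(trimethylsilyl)ethyl carnosate
Conditions: Cl3CC(=NH)OCH2CH2SiMe3, toluene, 100 °C, Ar
Reagents that add atoms: 2-(trimethylsilyl)ethyl 2,2,2-trichloroacetimidate, C[Si](C)(C)CCOC(=N)C(Cl)(Cl)Cl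
Why: Thermal trichloroacetimidate esterification: the acid protonates the imidate and is alkylated on oxygen, so the hindered C20 carbonyl is never attacked and the less acidic phenols stay free; the ester also blocks later lactonisation of C20 onto C7.

Step 2
Reactants: 2 2-(trimethylsilyl)ethyl carnosate
Product: 5 dimethyl cis,cis-muconate of ring-C-opened 2, via muconic anhydride 3 (not isolated), via muconic half-ester 4 (not isolated)
Conditions: mCPBA (2.2 equiv), CH2Cl2, 0 °C; aq. NaHCO3 wash; MeOH, DMAP (cat.), rt; Me3SiCHN2, MeOH–toluene, 0 °C
Reagents that add atoms: 3-chloroperoxybenzoic acid, OOC(=O)c1cccc(Cl)c1; methanol, CO; (trimethylsilyl)diazomethane, C[Si](C)(C)C=[N+]=[N-]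
Why: Peracid oxidises the catechol to the ortho-quinone and then inserts oxygen between its carbonyls (Baeyer–Villiger-type intradiol cleavage) to give 3; methanol opens the anhydride at the less hindered carbonyl and diazoalkane esterification completes 5. The decalin stereocentres are not touched.

Step 3
Reactants: 5 dimethyl cis,cis-muconate of ring-C-opened 2
Product: 6 C8=C14 diester (1,6-dihydro compound)
Conditions: SmI2 (2.5 equiv), THF–MeOH, −78 °C
Reagents that add atoms: none
Why: Electron-transfer 1,6-reduction of a muconate, the reaction type known from the reduction of muconic acid to its 3-ene: two electrons give the extended dienolate and kinetic protonation at both α-carbons (C9, C13) leaves the alkene at C8=C14. The new centres are formed as mixtures and are erased in steps 4 and 6.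

Step 4
Reactants: 6 C8=C14 diester
Product: 7 bicyclic β-keto ester (C8 ketone with C9 methyl ester)
Conditions: O3, CH2Cl2–MeOH, −78 °C; Me2S
Reagents that add atoms: ozone, [O-][O+]=O
Why: Ozonolysis of the only alkene with reductive work-up excises C12–C14 with the isopropyl group and leaves the C8 ketone beside the C9 ester.

Step 5
Reactants: 7 bicyclic β-keto ester
Product: 8 C9-alkylated keto diester
Conditions: Cs2CO3, BrCH2CO2Me, DMF, 0 °C → rt
Reagents that add atoms: methyl bromoacetate, COC(=O)CBr
Why: C-alkylation of a β-keto ester enolate with a reactive α-halo ester; the ester on C9 directs the new bond to C9 and away from C7. The C9 configuration is immaterial.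

Step 6
Reactants: 8 C9-alkylated keto diester
Product: 9 C8 ketone with 9β-CH2CO2Me (9α-H)
Conditions: LiCl, DMSO–H2O, 140 °C
Reagents that add atoms: none
Why: Krapcho dealkoxycarbonylation: chloride demethylates only the activated β-keto ester and the acid loses CO2; C9 then equilibrates through the enol to the equatorial side chain (9α-H), the configuration of the target.

Step 7
Reactants: 9 C8 ketone with 9β-CH2CO2Me
Product: 10 C8-methylidene methyl ester
Conditions: Ph3PCH3Br, KOtBu, toluene, 80 °C
Reagents that add atoms: methyltriphenylphosphonium bromide, C[P+](c1ccccc1)(c1ccccc1)c1ccccc1.[Br-]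
Why: Wittig methylenation of an α-substituted ketone; any epimerisation at C9 under the basic ylide returns to the same thermodynamic isomer.

Step 8
Reactants: 10 C8-methylidene methyl ester
Product: 11 decalin acetic acid
Conditions: LiOH, THF–MeOH–H2O, rt; dilute HCl work-up
Reagents that add atoms: lithium hydroxide, [Li+].[OH-]
Why: Saponification of the unhindered primary ester; the tertiary, neopentyl-type C20 silyl ester is inert to hydroxide.

Step 9
Reactants: 12 2-bromo-3-methoxybenzaldehyde
Product: 13 (2-bromo-3-methoxyphenyl)methanol
Conditions: NaBH4, MeOH, 0 °C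
Reagents that add atoms: none
Why: Borohydride reduction of an aromatic aldehyde.

Step 10
Reactants: 13 (2-bromo-3-methoxyphenyl)methanol
Product: 14 2-bromo-1-(chloromethyl)-3-methoxybenzene
Conditions: SOCl2, DMF (cat.), CH2Cl2, 0 °C → rt
Reagents that add atoms: thionyl chloride, O=S(Cl)Cl
Why: Chlorination of a benzylic alcohol; the chloride is chosen over the bromide to limit Wurtz coupling in step 11.

Step 11
Reactants: 14 2-bromo-1-(chloromethyl)-3-methoxybenzene, 15 geranyl chloride
Product: 17 2-bromo-1-[(3E)-4,8-dimethylnona-3,7-dienyl]-3-methoxybenzene, via benzylic Grignard reagent 16 (not isolated)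
Conditions: Mg, Et2O, 0 °C; then 15, Li2CuCl4 (3 mol%), THF, −20 °C → rt
Reagents that add atoms: none
Why: Magnesium inserts into the benzylic C–Cl bond faster than into the aryl C–Br bond; copper-catalysed allylic substitution of the primary chloride then occurs at the α-carbon with retention of the E alkene.

Step 12
Reactants: 17 aryl diene
Product: 18 14′-bromo-13′-methoxypodocarpa-8′,11′,13′-triene (5′α-H; 10′β-CH3)
Conditions: SbCl5·(R)-3,3′-dichloro-BINOL (1:1, 0.5 equiv), CH2Cl2, −78 °C
Reagents that add atoms: none
Why: Enantioselective proton-initiated cation–olefin bicyclisation with a Lewis acid-activated chiral Brønsted acid: the chiral acid selects the face of the terminal alkene, and the chair–chair antiperiplanar cascade gives the trans ring fusion (C5′, C10′). The arene closes para to the methoxy group, and the bromine blocks the other ortho site.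

Step 13
Reactants: 18 tricyclic bromide
Product: 19 7′-ketone of 18
Conditions: CrO3, AcOH–H2O, rt
Reagents that add atoms: chromium trioxide, O=[Cr](=O)=O
Why: Chromic acid oxidation of the only benzylic methylene, a standard reaction of podocarpatrienes.

Step 14
Reactants: 19 7′-ketone of 18
Product: 20 14′-bromo-13′-hydroxypodocarpa-8′,11′,13′-trien-7′-one
Conditions: BBr3, CH2Cl2, −78 → 0 °C
Reagents that add atoms: none
Why: Boron tribromide cleavage of an aryl methyl ether; the aryl ketone and bromide are stable, and nothing acid-sensitive is present yet.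

Step 15
Reactants: 20 phenol ketone
Product: 21 13′-O-methoxymethyl ether of 20
Conditions: MOMCl, i-Pr2NEt, CH2Cl2, 0 °C → rt
Reagents that add atoms: chloromethyl methyl ether, COCCl
Why: Acetal protection of the phenol as an ether that survives base and organometallics and falls later without protic acid.

Step 16
Reactants: 21 MOM ether ketone
Product: 22 7′β-alcohol (7′S)
Conditions: (R)-2-methyl-CBS-oxazaborolidine (20 mol%), BH3·SMe2, THF, −20 °C; MeOH
Reagents that add atoms: none
Why: Corey–Bakshi–Shibata reduction of an aryl alkyl ketone: the (R)-catalyst gives the (S)-carbinol as with 1-tetralone, and the substrate bias (axial hydride anti to the angular C10′ methyl) points the same way.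

Step 17
Reactants: 22 7′β-alcohol
Product: 23 7′β-triethylsilyl ether
Conditions: Et3SiOTf, 2,6-lutidine, CH2Cl2, −40 → 0 °C
Reagents that add atoms: triethylsilyl trifluoromethanesulfonate, CC[Si](CC)(CC)OS(=O)(=O)C(F)(F)F
Why: Silylation of a hindered secondary alcohol with a silyl triflate; a non-acyl group is needed at O7′ because an ester there would be attacked by the neighbouring ester enolate in step 19.

Step 18
Reactants: 23 7′β-triethylsilyl ether
Product: 24 tert-butyl arylacetate
Conditions: BrZnCH2CO2t-Bu (1.5 equiv), Pd(dba)2 (5 mol%), P(t-Bu)3 (10 mol%), THF, rt → 50 °C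
Reagents that add atoms: tert-butyl bromozincacetate, Br[Zn]CC(=O)OC(C)(C)C
Why: Palladium-catalysed α-arylation of an ester with its Reformatsky zinc enolate (Negishi-type coupling); the bulky, electron-rich phosphine permits oxidative addition and reductive elimination at the di-ortho-substituted bromide, and the neutral zinc reagent leaves acetal and silyl ether alone.

Step 19
Reactants: 11 decalin acetic acid, 24 tert-butyl arylacetate
Product: 26 α-aryl β-keto tert-butyl ester, via acyl imidazolide 25 (not isolated)
Conditions: 11, CDI, THF, rt; added to 24, LiN(SiMe3)2 (2.2 equiv), THF, −78 → −20 °C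
Reagents that add atoms: none
Why: Crossed Claisen acylation of a lithium ester enolate with an acyl imidazolide; the second equivalent of amide deprotonates the more acidic product and drives the reaction. The C20 silyl ester is too hindered to act as acyl donor.

Step 20
Reactants: 26 α-aryl β-keto tert-butyl ester, 27 methyl vinyl ketone
Product: 30 4″-aryl-4″-(tert-butoxycarbonyl)-3″-(decalinylmethyl)cyclohex-2″-enone, via Michael adduct 28 (not isolated), via aldol ketol 29 (not isolated)
Conditions: O-allyl-N-(9-anthracenylmethyl)cinchoninium or -cinchonidinium bromide (10 mol%; the pseudoenantiomer that gives the 4″R adduct 28), K2CO3 (s), toluene, −20 °C; then pyrrolidine, AcOH, 60 °C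
Reagents that add atoms: none
Why: Solid K2CO3 deprotonates 26 at the interface and the enolate, paired with the chiral ammonium cation, adds through its α-carbon to 27 (C4″–C5″ bond) to give 28; pyrrolidinium acetate then turns the methyl ketone into its terminal enamine, which attacks the neighbouring ketone to give 29, and loss of water forms the C2″=C3″ bond of 30. The closest known reaction type is the Robinson annulation of α-substituted β-keto esters with methyl vinyl ketone under cinchona ammonium phase-transfer catalysis. The one ring closes in the 6-(enolendo)-exo-trig mode. The one new stereocentre, C4″, is set in the Michael step by the catalyst, whose ion pair exposes one enolate face; the remote centres of the two halves should give only a weak bias, and both pseudoenantiomeric salts are available. The step needs C- over O-attack (a soft acceptor gives C), addition without retro-Claisen cleavage (no hydroxide or alkoxide is present) and closure from the methyl side: only the unhindered methyl ketone forms an enamine, its internal isomer could close only a four-membered ring, and the tert-butyl ester resists Dieckmann attack. Silyl ether, acetal, silyl ester and methylidene are inert to carbonate and to the buffered amine.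

Step 21
Reactants: 30 cyclohexenone with 7′-silyl ether
Product: 32 7′β-acetate, via 7′β-alcohol 31 (not isolated)
Conditions: PPTS, MeOH–CH2Cl2, rt; evaporate; Ac2O, DMAP, pyridine, rt
Reagents that add atoms: acetic anhydride, CC(=O)OC(C)=O
Why: Mild acid methanolysis removes the triethylsilyl ether and leaves the aryl MOM ether, tert-butyl ester and methylidene; acetylation follows at once. The acetate is installed before the carboxyl is freed so that O7′ cannot form a six-membered lactone.

Step 22
Reactants: 32 7′β-acetate
Product: 33 spirolactone enone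
Conditions: Me3SiOTf, 2,2′-bipyridyl, CH2Cl2, 0 °C → rt; H2O–THF; PPTS (cat.), toluene, 50 °C
Reagents that add atoms: none
Why: Silyl triflate with bipyridyl cleaves the MOM acetal through its pyridinium salt and the tert-butyl ester through its silyl ester without a free strong acid, so both 1,1-disubstituted alkenes, the benzylic acetate and the silyl ester survive. On hydrolysis the phenol closes the five-membered lactone onto the acid (5-exo-trig), helped by the quaternary α-carbon.

Step 23
Reactants: 33 spirolactone enone
Product: 34 trimethylsilyl enol ether (3″-H cis to the lactone carbonyl)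
Conditions: [(Ph3P)CuH]6 (0.4 equiv), Me3SiCl, THF, −40 °C → rt
Reagents that add atoms: chlorotrimethylsilane, C[Si](C)(C)Cl
Why: Conjugate reduction by the copper hydride cluster with silyl capture of the enolate: hydride enters C3″ axially from the lactone-carbonyl face, anti to the aryl carbon C14′ and its peri ring, so the CH2 link ends up equatorial and cis to the aryl carbon as in the target. The enol ether fixes the enolate towards C2″.

Step 24
Reactants: 34 trimethylsilyl enol ether
Product: 37 2″-methylidene ketone, via Mannich base 35 (not isolated), via methiodide 36 (not isolated)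
Conditions: [Me2N=CH2]I, CH2Cl2, rt; MeI; aq. NaHCO3, CH2Cl2
Reagents that add atoms: N,N-dimethylmethyleneiminium iodide, C=[N+](C)C.[I-]
Why: Mannich reaction of the silyl enol ether at C2″, quaternisation and E1cB loss of trimethylamine (Eschenmoser methylenation); bicarbonate is weak enough not to move the alkene into the ring.

Step 25
Reactants: 37 2″-methylidene ketone
Product: 38 2-(trimethylsilyl)ethyl ester of the target
Conditions: NaBH4, CeCl3·7H2O, MeOH–THF, −78 °C
Reagents that add atoms: none
Why: Luche 1,2-reduction: axial hydride delivery on the lactone-carbonyl face gives the equatorial C1″ alcohol cis to the C3″ side chain, and the cerium salt suppresses conjugate reduction of the exocyclic enone.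

Step 26
Reactants: 38 silyl ester of the target
Product: 39 CNP0558742.1
Conditions: Bu4NF, THF, 0 °C; dilute HCl work-up
Reagents that add atoms: none
Why: Fluoride attacks silicon and β-elimination releases ethene and the hindered carboxylate with no reaction at the C20 carbonyl; a lactone opened by fluoride should re-close on acidic work-up.

## Compound list

1 | carnosic acid | CC(C)c1cc2CC[C@H]3C(C)(C)CCC[C@]3(C(=O)O)c2c(O)c1O | starting material
2 | 2-(trimethylsilyl)ethyl carnosate (5α-H, 10β-ester) | CC(C)c1cc2CC[C@H]3C(C)(C)CCC[C@]3(C(=O)OCC[Si](C)(C)C)c2c(O)c1O | intermediate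
3 | decalin-fused seven-membered muconic anhydride of 2 (C11–O–C12) | CC(C)C1=CC2=C(C(=O)OC1=O)[C@@]1(C(=O)OCC[Si](C)(C)C)CCCC(C)(C)[C@@H]1CC2 | intermediate
4 | muconic half-ester (C12 methyl ester, C11 acid; 13Z) | OC(=O)C1=C(/C=C(/C(C)C)C(=O)OC)CC[C@H]2C(C)(C)CCC[C@]12C(=O)OCC[Si](C)(C)C | intermediate
5 | dimethyl cis,cis-muconate of ring-C-opened 2 (C8=C9, 13Z) | COC(=O)C1=C(/C=C(/C(C)C)C(=O)OC)CC[C@H]2C(C)(C)CCC[C@]12C(=O)OCC[Si](C)(C)C | intermediate
6 | 1,6-dihydro diester with C8=C14 alkene (C9/C13 and alkene isomers) | COC(=O)C1C(=CC(C(C)C)C(=O)OC)CC[C@H]2C(C)(C)CCC[C@]12C(=O)OCC[Si](C)(C)C | intermediate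
7 | trans-decalin β-keto ester: C8 ketone, C9 CO2Me, C10 CO2CH2CH2SiMe3, 4,4-dimethyl, 5α-H | COC(=O)C1C(=O)CC[C@H]2C(C)(C)CCC[C@]12C(=O)OCC[Si](C)(C)C | intermediate
8 | C9-(methoxycarbonylmethyl) derivative of 7 | COC(=O)CC1(C(=O)OC)C(=O)CC[C@H]2C(C)(C)CCC[C@]12C(=O)OCC[Si](C)(C)C | intermediate
9 | C8 ketone with 9β-CH2CO2Me (9α-H) | COC(=O)C[C@H]1C(=O)CC[C@H]2C(C)(C)CCC[C@]12C(=O)OCC[Si](C)(C)C | intermediate
10 | C8-methylidene analogue of 9 | COC(=O)C[C@H]1C(=C)CC[C@H]2C(C)(C)CCC[C@]12C(=O)OCC[Si](C)(C)C | intermediate
11 | decalin acetic acid (9β-CH2CO2H, C8 methylidene, C10 silyl ester) | OC(=O)C[C@H]1C(=C)CC[C@H]2C(C)(C)CCC[C@]12C(=O)OCC[Si](C)(C)C | intermediate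
12 | 2-bromo-3-methoxybenzaldehyde | COc1cccc(C=O)c1Br | starting material
13 | (2-bromo-3-methoxyphenyl)methanol | COc1cccc(CO)c1Br | intermediate
14 | 2-bromo-1-(chloromethyl)-3-methoxybenzene | COc1cccc(CCl)c1Br | intermediate
15 | geranyl chloride | CC(C)=CCC/C(C)=C/CCl | starting material
16 | (2-bromo-3-methoxybenzyl)magnesium chloride | COc1cccc(C[Mg]Cl)c1Br | intermediate
17 | 2-bromo-1-[(3E)-4,8-dimethylnona-3,7-dienyl]-3-methoxybenzene | COc1cccc(CC/C=C(\C)CCC=C(C)C)c1Br | intermediate
18 | 14′-bromo-13′-methoxypodocarpa-8′,11′,13′-triene (5′α-H, 10′β-CH3) | COc1ccc2c(c1Br)CC[C@H]1C(C)(C)CCC[C@]21C | intermediate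
19 | 7′-ketone of 18 | COc1ccc2c(c1Br)C(=O)C[C@H]1C(C)(C)CCC[C@]21C | intermediate
20 | 14′-bromo-13′-hydroxypodocarpa-8′,11′,13′-trien-7′-one | Oc1ccc2c(c1Br)C(=O)C[C@H]1C(C)(C)CCC[C@]21C | intermediate
21 | 13′-O-methoxymethyl ether of 20 | COCOc1ccc2c(c1Br)C(=O)C[C@H]1C(C)(C)CCC[C@]21C | intermediate
22 | 7′β-alcohol (7′S) of 21 | COCOc1ccc2c(c1Br)[C@@H](O)C[C@H]1C(C)(C)CCC[C@]21C | intermediate
23 | 7′β-triethylsilyl ether of 22 | COCOc1ccc2c(c1Br)[C@@H](O[Si](CC)(CC)CC)C[C@H]1C(C)(C)CCC[C@]21C | intermediate
24 | tert-butyl arylacetate (CH2CO2t-Bu on C14′) | COCOc1ccc2c(c1CC(=O)OC(C)(C)C)[C@@H](O[Si](CC)(CC)CC)C[C@H]1C(C)(C)CCC[C@]21C | intermediate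
25 | acyl imidazolide of 11 | C=C1CC[C@H]2C(C)(C)CCC[C@]2(C(=O)OCC[Si](C)(C)C)[C@H]1CC(=O)n1ccnc1 | intermediate
26 | tert-butyl 2-aryl-3-oxo ester carrying the decalin (α-carbon epimers/enol) | C=C1CC[C@H]2C(C)(C)CCC[C@]2(C(=O)OCC[Si](C)(C)C)[C@H]1CC(=O)C(C(=O)OC(C)(C)C)c1c(OCOC)ccc2c1[C@@H](O[Si](CC)(CC)CC)C[C@H]1C(C)(C)CCC[C@]21C | intermediate
27 | methyl vinyl ketone | CC(=O)C=C | starting material
28 | Michael adduct (quaternary carbon as in the target) | C=C1CC[C@H]2C(C)(C)CCC[C@]2(C(=O)OCC[Si](C)(C)C)[C@H]1CC(=O)[C@](CCC(C)=O)(C(=O)OC(C)(C)C)c1c(OCOC)ccc2c1[C@@H](O[Si](CC)(CC)CC)C[C@H]1C(C)(C)CCC[C@]21C | intermediate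
29 | aldol ketol (3″-hydroxycyclohexanone) | C=C1CC[C@H]2C(C)(C)CCC[C@]2(C(=O)OCC[Si](C)(C)C)[C@H]1CC1(O)CC(=O)CC[C@@]1(C(=O)OC(C)(C)C)c1c(OCOC)ccc2c1[C@@H](O[Si](CC)(CC)CC)C[C@H]1C(C)(C)CCC[C@]21C | intermediate
30 | 4″-aryl-4″-(tert-butoxycarbonyl)-3″-(decalinylmethyl)cyclohex-2″-enone, 7′-OSiEt3 | C=C1CC[C@H]2C(C)(C)CCC[C@]2(C(=O)OCC[Si](C)(C)C)[C@H]1CC1=CC(=O)CC[C@@]1(C(=O)OC(C)(C)C)c1c(OCOC)ccc2c1[C@@H](O[Si](CC)(CC)CC)C[C@H]1C(C)(C)CCC[C@]21C | intermediate
31 | 7′β-alcohol of 30 | C=C1CC[C@H]2C(C)(C)CCC[C@]2(C(=O)OCC[Si](C)(C)C)[C@H]1CC1=CC(=O)CC[C@@]1(C(=O)OC(C)(C)C)c1c(OCOC)ccc2c1[C@@H](O)C[C@H]1C(C)(C)CCC[C@]21C | intermediate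
32 | 7′β-acetate of 31 | C=C1CC[C@H]2C(C)(C)CCC[C@]2(C(=O)OCC[Si](C)(C)C)[C@H]1CC1=CC(=O)CC[C@@]1(C(=O)OC(C)(C)C)c1c(OCOC)ccc2c1[C@@H](OC(C)=O)C[C@H]1C(C)(C)CCC[C@]21C | intermediate
33 | spirolactone cyclohex-2″-enone | C=C1CC[C@H]2C(C)(C)CCC[C@]2(C(=O)OCC[Si](C)(C)C)[C@H]1CC1=CC(=O)CC[C@]12C(=O)Oc1ccc3c(c12)[C@@H](OC(C)=O)C[C@H]1C(C)(C)CCC[C@]31C | intermediate
34 | trimethylsilyl enol ether (C1″=C2″; 3″-H cis to lactone C=O) | C=C1CC[C@H]2C(C)(C)CCC[C@]2(C(=O)OCC[Si](C)(C)C)[C@H]1C[C@H]1C=C(O[Si](C)(C)C)CC[C@]12C(=O)Oc1ccc3c(c12)[C@@H](OC(C)=O)C[C@H]1C(C)(C)CCC[C@]31C | intermediate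
35 | 2″-(dimethylaminomethyl) ketone (Mannich base) | C=C1CC[C@H]2C(C)(C)CCC[C@]2(C(=O)OCC[Si](C)(C)C)[C@H]1C[C@H]1C(CN(C)C)C(=O)CC[C@]12C(=O)Oc1ccc3c(c12)[C@@H](OC(C)=O)C[C@H]1C(C)(C)CCC[C@]31C | intermediate
36 | trimethylammonium iodide of 35 | C=C1CC[C@H]2C(C)(C)CCC[C@]2(C(=O)OCC[Si](C)(C)C)[C@H]1C[C@H]1C(C[N+](C)(C)C)C(=O)CC[C@]12C(=O)Oc1ccc3c(c12)[C@@H](OC(C)=O)C[C@H]1C(C)(C)CCC[C@]31C.[I-] | intermediate
37 | 2″-methylidene-1″-ketone | C=C1CC[C@H]2C(C)(C)CCC[C@]2(C(=O)OCC[Si](C)(C)C)[C@H]1C[C@H]1C(=C)C(=O)CC[C@]12C(=O)Oc1ccc3c(c12)[C@@H](OC(C)=O)C[C@H]1C(C)(C)CCC[C@]31C | intermediate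
38 | 2-(trimethylsilyl)ethyl ester of the target (1″-OH cis to the 3″ side chain) | C=C1CC[C@H]2C(C)(C)CCC[C@]2(C(=O)OCC[Si](C)(C)C)[C@H]1C[C@H]1C(=C)[C@@H](O)CC[C@]12C(=O)Oc1ccc3c(c12)[C@@H](OC(C)=O)C[C@H]1C(C)(C)CCC[C@]31C | intermediate
39 | CNP0558742.1 | C=C1CC[C@H]2C(C)(C)CCC[C@]2(C(=O)O)[C@H]1C[C@H]1C(=C)[C@@H](O)CC[C@]12C(=O)Oc1ccc3c(c12)[C@@H](OC(C)=O)C[C@H]1C(C)(C)CCC[C@]31C | target

## Step count and risks

Total: 26 steps. Longest linear sequence: 18 steps (steps 9–18 from aldehyde 12, then steps 19–26). The decalin branch (steps 1–8) joins at step 19.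

**Step 20 (key step).** The most likely failure is poor facial selectivity at C4″: the enolate of an acyclic α-aryl keto ester with a twisted, di-ortho-substituted aryl group offers the ion pair little to grip, and the remote chirality may oppose the catalyst. The Michael addition may also be slow at so crowded a carbon, and the hindered internal ketone may condense slowly. Fallback: from 26, run the conjugate addition to 27 under a chiral divalent palladium aqua complex, [Pd(BINAP)(H2O)2](OTf)2 (a single enantiomer, as required for 28) in THF at −20 °C. This works through a chiral metal enolate under base-free conditions; either BINAP enantiomer is available. Isolate 28, separate any C4″ epimer there, and condense it with pyrrolidinium acetate to rejoin the route at 30.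

**Step 3.** The electron-transfer reduction may lose regiocontrol (1,4- in place of 1,6-delivery, over-reduction after base-induced reconjugation) because the tetrasubstituted diene is twisted. Fallback from 5: ozonolysis of the exposed side-chain alkene should give the formyl ester F1. Oxidation with NaClO2 gives the acid F2. (PhO)2P(O)N3 with Et3N gives the acyl azide F3, which rearranges on heating (Curtius) to the vinyl isocyanate F4. Aqueous acid hydrolyses F4 through the enamine to β-keto ester 7, where the route is rejoined.

**Step 5.** The alkylation creates a quaternary C9 beside the quaternary C10, so O-alkylation or no reaction may take over. Fallback from 7: allylation with allyl methyl carbonate and Pd(PPh3)4 (outer-sphere attack on a small π-allyl electrophile) to the C-allyl keto diester F5. Krapcho reaction gives the allyl ketone F6, ozonolysis the keto aldehyde F7, and NaClO2 oxidation the keto acid F8. Methylenation of F8 with excess Ph3P=CH2 rejoins the route at 11.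

**Step 19.** The hindered enolate of 24 may deprotonate imidazolide 25 at its CH2 group (ketene formation) faster than it attacks the carbonyl, so acylation stalls. Fallback from 10: i-Bu2AlH at −78 °C gives the aldehyde F9. Aldol addition of the lithium enolate of 24 (one equivalent of LiN(i-Pr)2) gives the β-hydroxy ester F10, and Dess–Martin oxidation rejoins the route at 26.

**Step 23.** Hydride transfer from the bulky copper cluster to a β-carbon that bears the CH2 link and adjoins the quaternary C4″ may be too slow, or may lose facial selectivity. Fallback from 33: rhodium-catalysed 1,4-hydrosilylation with RhCl(PPh3)3 and Et3SiH, which proceeds by silyl-metal addition and not by a hydride cluster, gives the triethylsilyl enol ether F11. Treated as in step 24, F11 rejoins the route at 37.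

## Further compounds

F0 | step 20 | none | none
F1 | step 3 | C8-formyl C9-methyl ester with C8=C9 alkene | COC(=O)C1=C(C=O)CC[C@H]2C(C)(C)CCC[C@]12C(=O)OCC[Si](C)(C)C
F2 | step 3 | C8-carboxylic acid of F1 | COC(=O)C1=C(C(=O)O)CC[C@H]2C(C)(C)CCC[C@]12C(=O)OCC[Si](C)(C)C
F3 | step 3 | acyl azide of F2 | COC(=O)C1=C(C(=O)N=[N+]=[N-])CC[C@H]2C(C)(C)CCC[C@]12C(=O)OCC[Si](C)(C)C
F4 | step 3 | C8 vinyl isocyanate | COC(=O)C1=C(N=C=O)CC[C@H]2C(C)(C)CCC[C@]12C(=O)OCC[Si](C)(C)C
F5 | step 5 | C9-allyl β-keto ester | C=CCC1(C(=O)OC)C(=O)CC[C@H]2C(C)(C)CCC[C@]12C(=O)OCC[Si](C)(C)C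
F6 | step 5 | 9β-allyl C8 ketone | C=CC[C@H]1C(=O)CC[C@H]2C(C)(C)CCC[C@]12C(=O)OCC[Si](C)(C)C
F7 | step 5 | C8 ketone with 9β-CH2CHO | O=CC[C@H]1C(=O)CC[C@H]2C(C)(C)CCC[C@]12C(=O)OCC[Si](C)(C)C
F8 | step 5 | C8 ketone with 9β-CH2CO2H | OC(=O)C[C@H]1C(=O)CC[C@H]2C(C)(C)CCC[C@]12C(=O)OCC[Si](C)(C)C
F9 | step 19 | decalin acetaldehyde | C=C1CC[C@H]2C(C)(C)CCC[C@]2(C(=O)OCC[Si](C)(C)C)[C@H]1CC=O
F10 | step 19 | tert-butyl 2-aryl-3-hydroxy ester (aldol adduct) | C=C1CC[C@H]2C(C)(C)CCC[C@]2(C(=O)OCC[Si](C)(C)C)[C@H]1CC(O)C(C(=O)OC(C)(C)C)c1c(OCOC)ccc2c1[C@@H](O[Si](CC)(CC)CC)C[C@H]1C(C)(C)CCC[C@]21C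
F11 | step 23 | triethylsilyl enol ether analogue of 34 | C=C1CC[C@H]2C(C)(C)CCC[C@]2(C(=O)OCC[Si](C)(C)C)[C@H]1C[C@H]1C=C(O[Si](CC)(CC)CC)CC[C@]12C(=O)Oc1ccc3c(c12)[C@@H](OC(C)=O)C[C@H]1C(C)(C)CCC[C@]31C
A1 | alternative 1 | decalin-fused cis,cis-muconic anhydride (C20 methyl ester) | CC(C)C1=CC2=C(C(=O)OC1=O)[C@@]1(C(=O)OC)CCCC(C)(C)[C@@H]1CC2
A2 | alternative 1 | methyl carnosate ortho-quinone | CC(C)C1=CC2=C(C(=O)C1=O)[C@@]1(C(=O)OC)CCCC(C)(C)[C@@H]1CC2
A3 | alternative 2 | 3β-hydroxy decalin with exocyclic methylene attached to the spirolactone enone | C=C1CC[C@H]2C(C)(C)[C@@H](O)CC[C@]2(CO[Si](C)(C)C(C)(C)C)[C@H]1CC1=CC(=O)CC[C@]12C(=O)Oc1ccc3c(c12)[C@@H](O[Si](C)(C)C(C)(C)C)C[C@H]1C(C)(C)CCC[C@]31C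
A4 | alternative 3 | spiro benzofuranone cyclohexene ketal with blocking bromine | C=C1CC[C@H]2C(C)(C)CCC[C@]2(C(=O)OCC[Si](C)(C)C)[C@H]1CC1=CC4(OCCO4)CC[C@]12C(=O)Oc1c(Br)cc3c(c12)[C@@H](OC(C)=O)C[C@H]1C(C)(C)CCC[C@]31C
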